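**Plan**
- Cuts, in retrosynthetic order: the five O-protecting groups; the bond from C3 to its resorcinol ring (back to a C3 carboxyl group); the C5–vinyl bond (back to an aryl bromide and a styrene); the C3–C3a bond (retro ring contraction to a flavanone); the C2–aryl bond of that flavanone (back to 6-bromochromone and an arylboronic acid).
- Enabling feature: O1, C2 with its 4-oxygenated aryl group, and the benzo ring C3a–C7a of the dihydrobenzofuran correspond to O1, C2, the 2-aryl group and ring A (C4a–C8a) of a flavanone. C3–C3a is the bond formed when C4a shifts from C4 to C3. Old C4 ends up outside the ring as an ester carbon on C3 and is later exchanged for the aryl group.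
- Forward order: the benzo and pyranone rings come with the chromone. The sequence is conjugate arylation, contraction of the six-membered ring to the five-membered ring, Heck coupling at C5, decarboxylative arylation at C3, then removal of the sulfonate and the methyl ethers.
- Stereochemistry: 2S comes from a chiral diene on rhodium. C3 is set trans under control of C2 twice, first by anti iodination followed by inversion, then by radical capture anti to the C2 aryl group. The E alkene comes from the Heck reaction.

Key step: step 4

Assumption: the (S,S) diene ligand is taken to deliver the aryl group to the same enone face as with simple cyclic enones, which corresponds to 2S in the chromone; if the sense proves opposite, the equally accessible (R,R) ligand is used.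

Step 1
Reactants: 1 4-(4,4,5,5-tetramethyl-1,3,2-dioxaborolan-2-yl)phenol (4-hydroxyphenylboronic acid pinacol ester)
Product: 2 4-(4,4,5,5-tetramethyl-1,3,2-dioxaborolan-2-yl)phenyl methanesulfonate
Conditions: MsCl (1.2 equiv), Et3N (1.5 equiv), CH2Cl2, 0 °C → rt
Reagents that add atoms: methanesulfonyl chloride, CS(=O)(=O)Cl
Why: O-sulfonylation of a phenol with a sulfonyl chloride and an amine base is routine, and the pinacol boronate is inert to it.

Step 2
Reactants: 2 4-(4,4,5,5-tetramethyl-1,3,2-dioxaborolan-2-yl)phenyl methanesulfonate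
Product: 3 [4-(methanesulfonyloxy)phenyl]boronic acid
Conditions: NaIO4 (3 equiv), NH4OAc (3 equiv), acetone–H2O, rt
Reagents that add atoms: water, O
Why: Periodate glycol cleavage of the released pinacol drives hydrolysis of the aryl pinacol boronate to the free boronic acid, the form of nucleophile for which conjugate additions to chromones are documented, and the sulfonate survives the near-neutral medium.

Step 3
Reactants: 3 [4-(methanesulfonyloxy)phenyl]boronic acid; 4 6-bromochromone (6-bromo-4H-1-benzopyran-4-one)
Product: 5 4-[(2S)-6-bromo-4-oxo-3,4-dihydro-2H-1-benzopyran-2-yl]phenyl methanesulfonate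
Conditions: 3 (2 equiv), [RhCl(C2H4)2]2 (2.5 mol %), (S,S)-2,5-diphenylbicyclo[2.2.2]octa-2,5-diene (5.5 mol %), aq KOH (0.2 equiv), toluene–H2O, 30 °C
Reagents that add atoms: none
Why: Rhodium-catalysed asymmetric 1,4-addition of an arylboronic acid (Hayashi–Miyaura reaction), documented for chromones with chiral diene ligands: the aryl group passes from boron to monovalent rhodium and inserts into C2=C3 on the face left open by the C2-symmetric diene, which sets 2S, while the aryl bromide and the sulfonate are inert to this metal and the small amount of base at mild temperature limits retro-oxa-Michael racemisation and 1,2-addition to the product ketone.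

Step 4
Reactants: 5 4-[(2S)-6-bromo-4-oxo-3,4-dihydro-2H-1-benzopyran-2-yl]phenyl methanesulfonate
Product: 8 methyl (2S,3S)-5-bromo-2-[4-(methanesulfonyloxy)phenyl]-2,3-dihydro-1-benzofuran-3-carboxylate, via enol ether 6 (not isolated), via iodane ketal 7 (not isolated)
Conditions: PhI(OAc)2 (1.2 equiv), conc. H2SO4 (cat.), HC(OMe)3 (solvent), rt; aq NaHCO3 work-up
Reagents that add atoms: trimethyl orthoformate, COC(OC)OC; (diacetoxyiodo)benzene, CC(=O)OI(OC(C)=O)c1ccccc1 (its atoms are held only in 7)
Why: Acid and orthoformate convert ketone 5 into enol ether 6, whose C3 attacks the trivalent iodine of PhI(OAc)2 on the face away from the pseudo-equatorial C2 aryl group while methanol caps C4, giving the 2,3-trans iodane ketal 7. In 7 the pseudo-equatorial C3–I bond is anti-periplanar to the ring bond C4–C4a, so loss of iodobenzene is assisted by C4a, which moves from C4 to C3 through a phenonium-like three-centre transition state, and the dimethoxycarbenium ion left at old C4 gives up one methyl group to acetate and becomes the methyl ester. The closest known reaction is exactly this one, the oxidative ring contraction of flavanones by hypervalent iodine or thallium trinitrate in trimethyl orthoformate, a cyclic case of the 1,2-aryl shift of α-functionalised aryl ketone ketals. The dihydrofuran ring is thus closed by a ring-contracting 1,2-shift that makes C3–C3a and not by an end-to-end cyclisation, with O1, C2 and the C2–aryl bond as spectators, so 2S is carried through unchanged. The new C3 centre results from anti iodination followed by inversion, both dictated by C2, which places the ester trans to the aryl group (3S). The step requires migration of C4a in preference to a shift of the C2 aryl group (isoflavone pathway), elimination (flavone pathway) or methanolysis at C3; the ring oxygen on C8a, ortho to C4a, raises the migratory aptitude of C4a, whereas the sulfonyloxy group makes the C2 aryl ring a poor bridging group and disfavours positive charge at C2.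

Step 5
Reactants: 8 methyl (2S,3S)-5-bromo-2-[4-(methanesulfonyloxy)phenyl]-2,3-dihydro-1-benzofuran-3-carboxylate; 9 3,5-dimethoxystyrene
Product: 10 methyl (2S,3S)-5-[(E)-2-(3,5-dimethoxyphenyl)ethenyl]-2-[4-(methanesulfonyloxy)phenyl]-2,3-dihydro-1-benzofuran-3-carboxylate
Conditions: 9 (1.3 equiv), Pd2(dba)3 (2 mol %), [HP(t-Bu)3]BF4 (8 mol %), Cy2NMe (1.3 equiv), 1,4-dioxane, rt → 50 °C
Reagents that add atoms: none
Why: Mizoroki–Heck reaction of an aryl bromide with a styrene, E-selective through syn insertion and syn β-hydride elimination; the bulky trialkylphosphine on zerovalent palladium allows a mild temperature and a hindered amine base, so the acidic C3–H next to the ester is neither epimerised nor lost in a ring-opening β-elimination, and this catalyst does not insert into aryl sulfonates.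

Step 6
Reactants: 10 methyl (2S,3S)-5-[(E)-2-(3,5-dimethoxyphenyl)ethenyl]-2-[4-(methanesulfonyloxy)phenyl]-2,3-dihydro-1-benzofuran-3-carboxylate
Product: 11 (2S,3S)-5-[(E)-2-(3,5-dimethoxyphenyl)ethenyl]-2-[4-(methanesulfonyloxy)phenyl]-2,3-dihydro-1-benzofuran-3-carboxylic acid
Conditions: Me3SnOH (6 equiv), ClCH2CH2Cl, 75 °C; 1 M HCl wash
Reagents that add atoms: trimethyltin hydroxide, C[Sn](C)(C)O
Why: Trimethyltin hydroxide cleaves methyl esters under essentially neutral conditions and is the established choice for 2,3-dihydrobenzofuran-3-carboxylates, which epimerise or ring-open with alkali hydroxides; the aryl mesylate, the methyl ethers and the stilbene are not affected.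

Step 7
Reactants: 11 (2S,3S)-5-[(E)-2-(3,5-dimethoxyphenyl)ethenyl]-2-[4-(methanesulfonyloxy)phenyl]-2,3-dihydro-1-benzofuran-3-carboxylic acid
Product: 12 1,3-dioxoisoindolin-2-yl (2S,3S)-5-[(E)-2-(3,5-dimethoxyphenyl)ethenyl]-2-[4-(methanesulfonyloxy)phenyl]-2,3-dihydro-1-benzofuran-3-carboxylate
Conditions: N-hydroxyphthalimide (1.1 equiv), DIC (1.1 equiv), DMAP (0.1 equiv), CH2Cl2, 0 °C → rt
Reagents that add atoms: N-hydroxyphthalimide, O=C1c2ccccc2C(=O)N1O
Why: Carbodiimide coupling (Steglich-type esterification) is the standard way to a redox-active ester, the near absence of base protects C2 from β-elimination, and any epimerisation at C3 would be harmless because that centre becomes a radical in step 9.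

Step 8
Reactants: 13 1-bromo-3,5-dimethoxybenzene
Product: 15 (3,5-dimethoxyphenyl)zinc chloride, via arylmagnesium bromide 14 (not isolated)
Conditions: Mg turnings, LiCl, THF, rt; then ZnCl2 (1.0 equiv, THF), 0 °C → rt; the solution is titrated against I2 and used as such
Reagents that add atoms: magnesium, [Mg] (held only in 14); zinc chloride, Cl[Zn]Cl
Why: Magnesium insertion into an aryl bromide assisted by LiCl, followed by transmetalation to ZnCl2, is the standard preparation of the arylzinc halide–LiCl solutions used in Negishi-type couplings.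

Step 9
Reactants: 12 1,3-dioxoisoindolin-2-yl (2S,3S)-5-[(E)-2-(3,5-dimethoxyphenyl)ethenyl]-2-[4-(methanesulfonyloxy)phenyl]-2,3-dihydro-1-benzofuran-3-carboxylate; 15 (3,5-dimethoxyphenyl)zinc chloride
Product: 16 4-[(2S,3S)-3-(3,5-dimethoxyphenyl)-5-[(E)-2-(3,5-dimethoxyphenyl)ethenyl]-2,3-dihydro-1-benzofuran-2-yl]phenyl methanesulfonate
Conditions: 15 (3 equiv), NiCl2·glyme (20 mol %), 4,4′-di-tert-butyl-2,2′-bipyridine (40 mol %), THF–DMF, rt; 1 M HCl work-up
Reagents that add atoms: none
Why: Nickel-catalysed decarboxylative Negishi-type arylation of a secondary redox-active ester: electron transfer from a monovalent aryl-nickel species releases phthalimide anion and CO2, the planar benzylic C3 radical recombines with divalent aryl-nickel on the face remote from the C2 aryl group, and fast reductive elimination from trivalent nickel gives the 2,3-trans product (3S) as with other 2-substituted cyclic acids, while β-scission of C2–O1 is held back because that ring bond lies close to the nodal plane of the radical orbital.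

Step 10
Reactants: 16 4-[(2S,3S)-3-(3,5-dimethoxyphenyl)-5-[(E)-2-(3,5-dimethoxyphenyl)ethenyl]-2,3-dihydro-1-benzofuran-2-yl]phenyl methanesulfonate
Product: 17 4-[(2S,3S)-3-(3,5-dimethoxyphenyl)-5-[(E)-2-(3,5-dimethoxyphenyl)ethenyl]-2,3-dihydro-1-benzofuran-2-yl]phenol
Conditions: 2 M aq NaOH (5 equiv), MeOH–THF, 45 °C, Ar; then 1 M HCl to pH 4
Reagents that add atoms: none
Why: Alkaline cleavage of an aryl methanesulfonate (S–O scission by hydroxide or by way of sulfene) frees the phenol, and with the ester gone no acidifying group remains at C3, so both stereocentres, the methyl ethers and the stilbene are inert.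

Step 11
Reactants: 17 4-[(2S,3S)-3-(3,5-dimethoxyphenyl)-5-[(E)-2-(3,5-dimethoxyphenyl)ethenyl]-2,3-dihydro-1-benzofuran-2-yl]phenol
Product: 18 (2S,3S)-trans-δ-viniferin, 5-[(2S,3S)-5-[(E)-2-(3,5-dihydroxyphenyl)ethenyl]-2-(4-hydroxyphenyl)-2,3-dihydro-1-benzofuran-3-yl]benzene-1,3-diol
Conditions: BBr3 (12 equiv, 1 M in CH2Cl2), CH2Cl2, −78 °C → rt, dark, Ar; ice-water quench
Reagents that add atoms: none
Why: Boron tribromide cleavage of aryl methyl ethers is the usual last step for methylated resveratrol oligomers, including those with a 2,3-diaryl-2,3-dihydrobenzofuran; no bond to a stereocentre is broken, and if C2–O1 ionised reversibly the intact C3 centre would steer reclosure back to the trans isomer.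

**Compound list**
1 | 4-(4,4,5,5-tetramethyl-1,3,2-dioxaborolan-2-yl)phenol | CC1(C)OB(OC1(C)C)c1ccc(O)cc1 | starting material
2 | 4-(4,4,5,5-tetramethyl-1,3,2-dioxaborolan-2-yl)phenyl methanesulfonate | CC1(C)OB(OC1(C)C)c1ccc(OS(C)(=O)=O)cc1 | intermediate
3 | [4-(methanesulfonyloxy)phenyl]boronic acid | CS(=O)(=O)Oc1ccc(B(O)O)cc1 | intermediate
4 | 6-bromochromone | O=c1ccoc2ccc(Br)cc12 | starting material
5 | 4-[(2S)-6-bromo-4-oxo-3,4-dihydro-2H-1-benzopyran-2-yl]phenyl methanesulfonate | CS(=O)(=O)Oc1ccc([C@@H]2CC(=O)c3cc(Br)ccc3O2)cc1 | intermediate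
6 | 4-[(2S)-6-bromo-4-methoxy-2H-1-benzopyran-2-yl]phenyl methanesulfonate (enol ether) | CS(=O)(=O)Oc1ccc([C@@H]2C=C(OC)c3cc(Br)ccc3O2)cc1 | intermediate
7 | 4-[(2R,3R)-3-[acetoxy(phenyl)-λ3-iodanyl]-6-bromo-4,4-dimethoxy-3,4-dihydro-2H-1-benzopyran-2-yl]phenyl methanesulfonate (2,3-trans; C2 is spatially unchanged, its descriptor changes because C3 now outranks the aryl group) | CS(=O)(=O)Oc1ccc([C@H]2Oc3ccc(Br)cc3C(OC)(OC)[C@@H]2I(OC(C)=O)c2ccccc2)cc1 | intermediate
8 | methyl (2S,3S)-5-bromo-2-[4-(methanesulfonyloxy)phenyl]-2,3-dihydro-1-benzofuran-3-carboxylate | CS(=O)(=O)Oc1ccc([C@H]2Oc3ccc(Br)cc3[C@@H]2C(=O)OC)cc1 | intermediate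
9 | 3,5-dimethoxystyrene | C=Cc1cc(OC)cc(OC)c1 | starting material
10 | methyl (2S,3S)-5-[(E)-2-(3,5-dimethoxyphenyl)ethenyl]-2-[4-(methanesulfonyloxy)phenyl]-2,3-dihydro-1-benzofuran-3-carboxylate | CS(=O)(=O)Oc1ccc([C@H]2Oc3ccc(/C=C/c4cc(OC)cc(OC)c4)cc3[C@@H]2C(=O)OC)cc1 | intermediate
11 | (2S,3S)-5-[(E)-2-(3,5-dimethoxyphenyl)ethenyl]-2-[4-(methanesulfonyloxy)phenyl]-2,3-dihydro-1-benzofuran-3-carboxylic acid | CS(=O)(=O)Oc1ccc([C@H]2Oc3ccc(/C=C/c4cc(OC)cc(OC)c4)cc3[C@@H]2C(=O)O)cc1 | intermediate
12 | 1,3-dioxoisoindolin-2-yl (2S,3S)-5-[(E)-2-(3,5-dimethoxyphenyl)ethenyl]-2-[4-(methanesulfonyloxy)phenyl]-2,3-dihydro-1-benzofuran-3-carboxylate | CS(=O)(=O)Oc1ccc([C@H]2Oc3ccc(/C=C/c4cc(OC)cc(OC)c4)cc3[C@@H]2C(=O)ON2C(=O)c3ccccc3C2=O)cc1 | intermediate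
13 | 1-bromo-3,5-dimethoxybenzene | COc1cc(Br)cc(OC)c1 | starting material
14 | (3,5-dimethoxyphenyl)magnesium bromide | COc1cc([Mg]Br)cc(OC)c1 | intermediate
15 | (3,5-dimethoxyphenyl)zinc chloride | COc1cc([Zn]Cl)cc(OC)c1 | intermediate
16 | 4-[(2S,3S)-3-(3,5-dimethoxyphenyl)-5-[(E)-2-(3,5-dimethoxyphenyl)ethenyl]-2,3-dihydro-1-benzofuran-2-yl]phenyl methanesulfonate | CS(=O)(=O)Oc1ccc([C@H]2Oc3ccc(/C=C/c4cc(OC)cc(OC)c4)cc3[C@@H]2c2cc(OC)cc(OC)c2)cc1 | intermediate
17 | 4-[(2S,3S)-3-(3,5-dimethoxyphenyl)-5-[(E)-2-(3,5-dimethoxyphenyl)ethenyl]-2,3-dihydro-1-benzofuran-2-yl]phenol | Oc1ccc([C@H]2Oc3ccc(/C=C/c4cc(OC)cc(OC)c4)cc3[C@@H]2c2cc(OC)cc(OC)c2)cc1 | intermediate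
18 | (2S,3S)-trans-δ-viniferin | Oc1ccc([C@H]2Oc3ccc(/C=C/c4cc(O)cc(O)c4)cc3[C@@H]2c2cc(O)cc(O)c2)cc1 | target

Total step count: 11. Longest linear sequence: 10 (steps 1–7 and 9–11); step 8 is a one-step side branch.

**Steps most likely to fail**

Step 9.
- What may go wrong: capture of the stabilised benzylic radical by nickel may be too slow, so that radical dimerisation, hydrogen abstraction or β-hydride loss with aromatisation of the furan ring overtakes C–C bond formation. Low-valent nickel may also insert into the aryl C–O bond of the sulfonate.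
- Fallback: it sets out from 8 (with 14 and 9) and rejoins the route at 16. The order of the two couplings is inverted and nickel is replaced by iron.
- Sequence: 8 is hydrolysed with Me3SnOH to the 5-bromo carboxylic acid F1. This is esterified with N-hydroxyphthalimide and DIC to its redox-active ester F2. F2 is coupled under Fe(acac)3 and 1,2-bis(diphenylphosphino)benzene catalysis in THF at rt with bis(3,5-dimethoxyphenyl)zinc F3, made from 14 and half an equivalent of ZnCl2. This gives the trans 5-bromo-2,3-diaryl-2,3-dihydrobenzofuran F4. A Heck reaction of F4 with 9 under the conditions of step 5 then gives 16.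
- Why it should help: this catalyst family couples benzylic radicals with arylzinc reagents rapidly and leaves aryl bromides and sulfonates alone. The Heck reaction now runs on a substrate that has no base-sensitive ester.

Step 4.
- What may go wrong: iodobenzene may leave by elimination (dehydrogenation of the heterocycle) or by methanolysis at C3. The C2 aryl group may migrate from the diaxial conformer. Enol ether formation may be sluggish because the ketone is conjugated with the ring oxygen.
- Fallback: it sets out from 5 and rejoins at 8. The same C4a shift is kept, but functionalisation and migration are separated.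
- Sequence: enol ether 6 is generated with HC(OMe)3 and TsOH in MeOH and trapped with N-bromosuccinimide at 0 °C, anti to the C2 aryl group. This gives the isolable 2,3-trans 3-bromo 4,4-dimethyl ketal F5, which is purified. AgBF4 in CH2Cl2 then abstracts bromide in the absence of an external nucleophile, so that only ionisation assisted by C4a remains. This is the α-halo ketal 1,2-aryl rearrangement used for 2-arylpropionates. Aqueous work-up of the dimethoxycarbenium salt gives 8.

Step 11.
- What may go wrong: the Lewis acid may ionise the C2–O1 bond with help from the oxygenated C2 aryl ring, followed by oligomerisation. HBr may protonate the electron-rich stilbene.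
- Fallback: it sets out from 16 and rejoins at 18, bypassing 17, by swapping the two deprotections.
- Sequence: BBr3 is applied to 16, where the sulfonate keeps the C2 aryl ring electron-poor and blocks ionisation at C2, giving the tetraphenol mesylate F6. The sulfonate is then removed with degassed aq NaOH in MeOH under argon in the presence of sodium dithionite, followed by cold acidification, to give 18.

**Further compounds**
F1 | step 9 | (2S,3S)-5-bromo-2-[4-(methanesulfonyloxy)phenyl]-2,3-dihydro-1-benzofuran-3-carboxylic acid | CS(=O)(=O)Oc1ccc([C@H]2Oc3ccc(Br)cc3[C@@H]2C(=O)O)cc1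
F2 | step 9 | 1,3-dioxoisoindolin-2-yl (2S,3S)-5-bromo-2-[4-(methanesulfonyloxy)phenyl]-2,3-dihydro-1-benzofuran-3-carboxylate | CS(=O)(=O)Oc1ccc([C@H]2Oc3ccc(Br)cc3[C@@H]2C(=O)ON2C(=O)c3ccccc3C2=O)cc1
F3 | step 9 | bis(3,5-dimethoxyphenyl)zinc | COc1cc([Zn]c2cc(OC)cc(OC)c2)cc(OC)c1
F4 | step 9 | 4-[(2S,3S)-5-bromo-3-(3,5-dimethoxyphenyl)-2,3-dihydro-1-benzofuran-2-yl]phenyl methanesulfonate | CS(=O)(=O)Oc1ccc([C@H]2Oc3ccc(Br)cc3[C@@H]2c2cc(OC)cc(OC)c2)cc1
F5 | step 4 | 4-[(2R,3R)-3,6-dibromo-4,4-dimethoxy-3,4-dihydro-2H-1-benzopyran-2-yl]phenyl methanesulfonate (2,3-trans) | CS(=O)(=O)Oc1ccc([C@H]2Oc3ccc(Br)cc3C(OC)(OC)[C@@H]2Br)cc1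
F6 | step 11 | 4-[(2S,3S)-3-(3,5-dihydroxyphenyl)-5-[(E)-2-(3,5-dihydroxyphenyl)ethenyl]-2,3-dihydro-1-benzofuran-2-yl]phenyl methanesulfonate | CS(=O)(=O)Oc1ccc([C@H]2Oc3ccc(/C=C/c4cc(O)cc(O)c4)cc3[C@@H]2c2cc(O)cc(O)c2)cc1
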